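**Retrosynthetic overview**

1. 19 ⇐ 18 (CO2Me → CH2OH) ⇐ transannular Ireland–Claisen ring contraction of the macro-bridged δ-lactone 15: the lactone C–O bond is traded for the C15–C11 bond, creating the quaternary centre, C11, the cyclohexene and the 12-membered ring together.
2. 15 ⇐ radical macrocyclization (C1–C2 bond of the target) of chloro lactone 14, entering trans to the lactone side chain.
3. 14 ⇐ key step, C–O ring closure: enantioselective vinylogous aldol–lactonization of formyl enoate 8 with silyl dienolate 12; this lactone C–O stereocentre is the only one set by a catalyst and is relayed to all three carbon stereocentres.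
4. 8 ⇐ cross-metathesis and oxidation of (2E,6Z)-farnesyl chloride 5 (from nerylacetone 1); 12 ⇐ methyl but-3-enoate 9 + bromide 10.
5. Ring order: δ-lactone (step 8), 14-membered carbocycle (step 9), then cyclohexene and 12-membered ring in one step (step 10).

The copper/Tol-BINAP step requires Re-face attack on the aldehyde, with the facial sense chosen by the ligand enantiomer.

**Step 1**
Reactants: 1 nerylacetone [(5Z)-6,10-dimethylundeca-5,9-dien-2-one]; 2 triethyl phosphonoacetate
Product: 3 ethyl (2E,6Z)-3,7,11-trimethyldodeca-2,6,10-trienoate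
Conditions: NaH, THF, 0 °C to rt; minor 2Z isomer removed by chromatography
Reagents that add atoms: none
Why: Horner–Wadsworth–Emmons olefination of the methyl ketone gives the trisubstituted enoate with the usual E preference (about 4:1) and leaves the 6Z olefin untouched.

**Step 2**
Reactants: 3 ethyl (2E,6Z)-farnesoate
Product: 4 (2E,6Z)-3,7,11-trimethyldodeca-2,6,10-trien-1-ol
Conditions: i-Bu2AlH (2.2 equiv), CH2Cl2, −78 °C; aq. KNaC4H4O6
Reagents that add atoms: none
Why: 1,2-reduction of the enoate by the aluminium hydride gives the allylic alcohol without touching the olefin geometry.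

**Step 3**
Reactants: 4 (2E,6Z)-farnesol
Product: 5 (2E,6Z)-1-chloro-3,7,11-trimethyldodeca-2,6,10-triene
Conditions: N-chlorosuccinimide, Me2S, CH2Cl2, −40 to 0 °C
Reagents that add atoms: N-chlorosuccinimide O=C1CCC(=O)N1Cl
Why: Corey–Kim chlorination displaces the alkoxysulfonium group by chloride at the primary carbon, without allylic transposition or E/Z loss.

**Step 4**
Reactants: 5 (2E,6Z)-farnesyl chloride; 6 methyl 2-(hydroxymethyl)acrylate
Product: 7 methyl (2E,6Z,10E)-12-chloro-2-(hydroxymethyl)-6,10-dimethyldodeca-2,6,10-trienoate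
Conditions: second-generation Hoveyda–Grubbs catalyst [RuCl2(H2IMes)(=CH-C6H4-2-O-i-Pr)] (3 mol%), 6 (5 equiv), toluene, 80 °C, argon sweep
Reagents that add atoms: none
Why: Olefin cross-metathesis at the prenyl terminus (loss of isobutene), the least hindered trisubstituted olefin, with a methacrylate-type partner gives the thermodynamic E enoate, with the chain trans to CO2Me and cis to CH2OH.

**Step 5**
Reactants: 7 hydroxymethyl enoate
Product: 8 methyl (2E,6Z,10E)-12-chloro-2-formyl-6,10-dimethyldodeca-2,6,10-trienoate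
Conditions: MnO2 (activated, 15 equiv), CH2Cl2, rt
Reagents that add atoms: none
Why: Chemoselective allylic alcohol oxidation; the chain stays cis to the formyl group, which is also the more stable arrangement of an alkylidene formylacetate.

**Step 6**
Reactants: 9 methyl but-3-enoate; 10 5-bromo-2-methylpent-2-ene
Product: 11 methyl 2-(4-methylpent-3-en-1-yl)but-3-enoate (racemic)
Conditions: LiN(i-Pr)2, THF/DMPU, −78 °C; then 10, −78 °C to rt
Reagents that add atoms: none
Why: Ester dienolate alkylation is α-selective under kinetic control, and the racemic centre is erased in the next step.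

**Step 7**
Reactants: 11 methyl 2-(4-methylpent-3-en-1-yl)but-3-enoate
Product: 12 {[1-methoxy-2-(4-methylpent-3-en-1-yl)buta-1,3-dien-1-yl]oxy}trimethylsilane (ketene acetal isomers)
Conditions: LiN(i-Pr)2, THF, −78 °C; Me3SiCl; distillation
Reagents that add atoms: chlorotrimethylsilane C[Si](C)(C)Cl
Why: O-silylation of the lithium dienolate gives the silyl ketene acetal (silyl dienolate).

**Step 8**
Reactants: 8 formyl enoate; 12 silyl dienolate
Product: 14 methyl (2E,6Z,10E)-12-chloro-6,10-dimethyl-2-[(2R)-5-(4-methylpent-3-en-1-yl)-6-oxo-3,6-dihydro-2H-pyran-2-yl]dodeca-2,6,10-trienoate, via O-silyl aldol adduct 13 (not isolated)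
Conditions: Cu(OTf)2 (10 mol%), Tol-BINAP (11 mol%, enantiomer chosen for the R centre of 14), Bu4N[Ph3SiF2] (20 mol%), THF, −78 to −40 °C
Reagents that add atoms: none
Why: Proposed new method: fluoride transfers the dienolate from silicon to a chiral monovalent copper–bisphosphine centre. The copper dienolate adds through its γ-carbon to the aldehyde C=O in a closed metallo-aldol transition state, so 1,2-addition should be preferred over 1,4-attack on the alkylidene carbon, and this sets the (R) carbinol centre. Because the new enoate is Z, the copper aldolate acylates intramolecularly (C–O ring closure with loss of MeOSiMe3) to the α-alkylated unsaturated δ-lactone. The closest known reaction is the copper fluoride/bisphosphine-catalysed vinylogous Mukaiyama aldol–lactonization of simple aldehydes with ester silyl dienolates; new here are the α-alkylated dienolate and the 2-formyl-2-enoate electrophile.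

**Step 9**
Reactants: 14 chloro lactone
Product: 15 methyl (1S,3E,7Z,11E,13R)-4,8-dimethyl-16-(4-methylpent-3-en-1-yl)-15-oxo-14-oxabicyclo[11.3.1]heptadeca-3,7,11-triene-12-carboxylate (C16 epimers)
Conditions: Bu3SnH (1.3 equiv), AIBN (0.2 equiv), syringe pump over 10 h into benzene (3 mM), 80 °C
Reagents that add atoms: none
Why: Radical macrocyclization (intramolecular Giese addition, 14-exo), of the kind known for 14-membered cembranoid closures of allylic radicals onto enones: the E allyl radical adds through its primary terminus to the lactone β-carbon by axial attack anti to the pseudo-equatorial side chain (sets C1, trans to C13), attack on the acyclic enoate would need a 10-membered ring, and the α-acyl radical is reduced by the tin hydride.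

**Step 10**
Reactants: 15 macro-bridged lactone
Product: 18 (1S,3E,7Z,11S,15S)-12-(methoxycarbonyl)-4,8-dimethyl-15-(4-methylpent-3-en-1-yl)bicyclo[9.3.1]pentadeca-3,7,12-triene-15-carboxylic acid, via silyl ketene acetal 16 (not isolated), via trimethylsilyl ester 17 (not isolated)
Conditions: LiN(i-Pr)2 added to 15 and Me3SiCl/Et3N, THF, −78 °C to rt; toluene, 105 °C; then 1 M HCl
Reagents that add atoms: none
Why: Ireland–Claisen rearrangement used as a lactone ring contraction: the cyclic ketene acetal can reach the alkene only through a boat transition state, suprafacial to the breaking C–O bond, so the trans lactone places CO2H cis to the C1–C2 bond and the enoate geometry (ring chain cis to the carbinol carbon) places the C11–C10 bond anti to CO2H, setting C15 and C11 as single isomers; the internal Me3SiCl quench keeps the enolate from adding to the enoate.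

**Step 11**
Reactants: 18 acid ester
Product: 19 (1S,3E,7Z,11S,15S)-12-(hydroxymethyl)-4,8-dimethyl-15-(4-methylpent-3-en-1-yl)bicyclo[9.3.1]pentadeca-3,7,12-triene-15-carboxylic acid (target, CNP0267152.2)
Conditions: i-Bu2AlH (4 equiv), CH2Cl2, −78 to −20 °C; aq. KNaC4H4O6, then pH 3
Reagents that add atoms: none
Why: The hindered quaternary acid is held as an inert aluminium carboxylate while the conjugated methyl ester undergoes 1,2-reduction to the allylic alcohol; no stereocentre is touched.

**Compound list**

1 | nerylacetone, (5Z)-6,10-dimethylundeca-5,9-dien-2-one | CC(=O)CC/C=C(C)\CCC=C(C)C | starting material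
2 | triethyl phosphonoacetate | CCOC(=O)CP(=O)(OCC)OCC | starting material
3 | ethyl (2E,6Z)-3,7,11-trimethyldodeca-2,6,10-trienoate | CCOC(=O)/C=C(\C)CC/C=C(C)\CCC=C(C)C | intermediate
4 | (2E,6Z)-farnesol | OC/C=C(\C)CC/C=C(C)\CCC=C(C)C | intermediate
5 | (2E,6Z)-farnesyl chloride | ClC/C=C(\C)CC/C=C(C)\CCC=C(C)C | intermediate
6 | methyl 2-(hydroxymethyl)acrylate | C=C(CO)C(=O)OC | starting material
7 | methyl (2E,6Z,10E)-12-chloro-2-(hydroxymethyl)-6,10-dimethyldodeca-2,6,10-trienoate | ClC/C=C(\C)CC/C=C(C)\CC/C=C(\CO)C(=O)OC | intermediate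
8 | methyl (2E,6Z,10E)-12-chloro-2-formyl-6,10-dimethyldodeca-2,6,10-trienoate | ClC/C=C(\C)CC/C=C(C)\CC/C=C(\C=O)C(=O)OC | intermediate
9 | methyl but-3-enoate | C=CCC(=O)OC | starting material
10 | 5-bromo-2-methylpent-2-ene | CC(C)=CCCBr | starting material
11 | methyl 2-(4-methylpent-3-en-1-yl)but-3-enoate (racemic) | C=CC(CCC=C(C)C)C(=O)OC | intermediate
12 | {[1-methoxy-2-(4-methylpent-3-en-1-yl)buta-1,3-dien-1-yl]oxy}trimethylsilane | C=CC(CCC=C(C)C)=C(OC)O[Si](C)(C)C | intermediate
13 | open-chain γ-aldol adduct, (R)-carbinol as O-trimethylsilyl ether, new enoate Z (not isolated) | ClC/C=C(\C)CC/C=C(C)\CC/C=C(\[C@H](O[Si](C)(C)C)C/C=C(/CCC=C(C)C)C(=O)OC)C(=O)OC | intermediate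
14 | methyl (2E,6Z,10E)-12-chloro-6,10-dimethyl-2-[(2R)-5-(4-methylpent-3-en-1-yl)-6-oxo-3,6-dihydro-2H-pyran-2-yl]dodeca-2,6,10-trienoate | ClC/C=C(\C)CC/C=C(C)\CC/C=C(\[C@H]1CC=C(CCC=C(C)C)C(=O)O1)C(=O)OC | intermediate
15 | methyl (1S,3E,7Z,11E,13R)-4,8-dimethyl-16-(4-methylpent-3-en-1-yl)-15-oxo-14-oxabicyclo[11.3.1]heptadeca-3,7,11-triene-12-carboxylate, δ-lactone trans-bridged by the 14-membered ring, C16 epimers | O=C1O[C@@H]2C[C@@H](C1CCC=C(C)C)C/C=C(\C)CC/C=C(C)\CC/C=C2/C(=O)OC | intermediate
16 | trimethylsilyl ketene acetal of 15 (not isolated) | C[Si](C)(C)OC=1O[C@@H]2C[C@@H](C=1CCC=C(C)C)C/C=C(\C)CC/C=C(C)\CC/C=C2/C(=O)OC | intermediate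
17 | trimethylsilyl ester of 18 (not isolated) | CC(C)=CCC[C@]1(C(=O)O[Si](C)(C)C)[C@@H]2CC=C(C(=O)OC)[C@@H]1CC/C(C)=C\CC/C(C)=C/C2 | intermediate
18 | (1S,3E,7Z,11S,15S)-12-(methoxycarbonyl)-4,8-dimethyl-15-(4-methylpent-3-en-1-yl)bicyclo[9.3.1]pentadeca-3,7,12-triene-15-carboxylic acid | CC(C)=CCC[C@]1(C(=O)O)[C@@H]2CC=C(C(=O)OC)[C@@H]1CC/C(C)=C\CC/C(C)=C/C2 | intermediate
19 | (1S,3E,7Z,11S,15S)-12-(hydroxymethyl)-4,8-dimethyl-15-(4-methylpent-3-en-1-yl)bicyclo[9.3.1]pentadeca-3,7,12-triene-15-carboxylic acid | CC(C)=CCC[C@]1(C(=O)O)[C@@H]2CC=C(CO)[C@@H]1CC/C(C)=C\CC/C(C)=C/C2 | target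

**Step count and risks**

Total: 11 steps. Longest linear sequence: 9 steps (1, 2, 3, 4, 5, 8, 9, 10, 11); steps 6 and 7 form the side branch.

Steps most likely to fail:

Step 8 (the proposed new step). The risks are 1,4-addition of the dienolate to the alkylidene carbon instead of the aldehyde, and modest enantioselectivity. The fallback uses known chemistry, sets out from 8 and comes back at 14. Allylboration of 8 with (+)-B-allyldiisopinocampheylborane (Et2O, −100 °C, ethanolamine work-up) gives the (R)-homoallylic alcohol F4. In parallel, 2 is alkylated with 10 (NaH, DMSO) to the phosphonate F5, which with aqueous formaldehyde and K2CO3 gives ethyl 2-(4-methylpent-3-en-1-yl)acrylate F6, saponified by LiOH to the acid F7. Esterification of F4 with F7 (DCC, DMAP) gives the diene ester F8, and ring-closing metathesis (second-generation Grubbs catalyst [RuCl2(H2IMes)(PCy3)(=CHPh)], CH2Cl2, 40 °C) closes lactone 14.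

Step 9 (radical macrocyclization). The risks are simple reduction of the allyl radical, partial E/Z scrambling of the allyl radical, and cis instead of trans entry. The fallback replaces the radical closure by an anionic one; it sets out from 14 and comes back at 15. Displacement of chloride with NaSO2Ph (DMF, rt) gives the allylic sulfone F9. LiN(SiMe3)2 (THF/DMPU, −78 °C, 2 mM) generates the sulfonyl-stabilised allyl anion, whose intramolecular 1,4-addition to the lactone closes the 14-membered ring as the sulfonyl lactone F10; the addition is reversible, so the more stable trans-bridged isomer can accumulate. SmI2 (THF/HMPA, −78 °C) then removes the sulfonyl group to give 15.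

Step 4 (cross-metathesis). The risks are competing metathesis at the internal trisubstituted olefin and low conversion of two hindered partners. The fallback builds the enoate by olefination instead; it sets out from 5 and comes back at 7. NBS in THF/H2O (0 °C) gives the terminal bromohydrin F1 selectively, K2CO3 in MeOH closes it to the terminal epoxide F2, and H5IO6 (THF/Et2O) cleaves it to the aldehyde F3. Horner–Wadsworth–Emmons olefination of F3 with methyl 2-(dimethoxyphosphoryl)-3-hydroxypropanoate (K2CO3, THF/H2O) returns 7 after removal of the Z isomer.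

**Further compounds**

F1 | step 4 | (2E,6Z)-10-bromo-1-chloro-3,7,11-trimethyldodeca-2,6-dien-11-ol (racemic) | ClC/C=C(\C)CC/C=C(C)\CCC(Br)C(C)(C)O
F2 | step 4 | (2E,6Z)-1-chloro-10,11-epoxy-3,7,11-trimethyldodeca-2,6-diene (racemic) | ClC/C=C(\C)CC/C=C(C)\CCC1OC1(C)C
F3 | step 4 | (4Z,8E)-10-chloro-4,8-dimethyldeca-4,8-dienal | ClC/C=C(\C)CC/C=C(C)\CCC=O
F4 | step 8 | methyl (2E,6Z,10E)-12-chloro-2-[(1R)-1-hydroxybut-3-en-1-yl]-6,10-dimethyldodeca-2,6,10-trienoate | ClC/C=C(\C)CC/C=C(C)\CC/C=C(\[C@H](O)CC=C)C(=O)OC
F5 | step 8 | ethyl 2-(diethoxyphosphoryl)-6-methylhept-5-enoate | CCOC(=O)C(CCC=C(C)C)P(=O)(OCC)OCC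
F6 | step 8 | ethyl 2-(4-methylpent-3-en-1-yl)acrylate | CCOC(=O)C(=C)CCC=C(C)C
F7 | step 8 | 2-(4-methylpent-3-en-1-yl)acrylic acid | OC(=O)C(=C)CCC=C(C)C
F8 | step 8 | methyl (2E,6Z,10E)-12-chloro-6,10-dimethyl-2-[(1R)-1-{[2-(4-methylpent-3-en-1-yl)acryloyl]oxy}but-3-en-1-yl]dodeca-2,6,10-trienoate | ClC/C=C(\C)CC/C=C(C)\CC/C=C(\[C@@H](CC=C)OC(=O)C(=C)CCC=C(C)C)C(=O)OC
F9 | step 9 | methyl (2E,6Z,10E)-6,10-dimethyl-2-[(2R)-5-(4-methylpent-3-en-1-yl)-6-oxo-3,6-dihydro-2H-pyran-2-yl]-12-(phenylsulfonyl)dodeca-2,6,10-trienoate | O=S(=O)(c1ccccc1)C/C=C(\C)CC/C=C(C)\CC/C=C(\[C@H]1CC=C(CCC=C(C)C)C(=O)O1)C(=O)OC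
F10 | step 9 | 2-(phenylsulfonyl) derivative of 15 (epimers at C2 and C16) | O=C1O[C@@H]2C[C@@H](C1CCC=C(C)C)C(S(=O)(=O)c1ccccc1)/C=C(\C)CC/C=C(C)\CC/C=C2/C(=O)OC
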